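Dissolving has a larger coefficient than ring closure, 0.245 h⁻¹ against 0.0996 h⁻¹, and two chemists read that comparison differently for this flask.

    J → G (k1 = 0.0996 h⁻¹)
    E ⇌ J, rate k2*(cs2 - [J]) while solid is left; crystals form when [J] > cs2 (cs2 = 0.78 M, k2 = 0.245 h⁻¹)
    J + Z → J.Z (k3 = 0.0273 M⁻¹ h⁻¹)
    2 J → J2 (k4 = 0.0465 M⁻¹ h⁻¹)

E 2.2 M; Z 0.440 M; time 20 h

1. G at 20 h, in percent of the E charged
2. the change that raises the amount of G at 20 h, in percent of the E charged most ("none" if none brings more than 2 percentage points) (larch / elm / none)
3. amount of G at 20 h, in percent of the E charged, after elm

- larch: doubling the dissolution coefficient of step 2, all else as stated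
- elm: doubling the solubility in step 2, all else as stated

- in percentages every species weighs as the E in it: one J2 counts as two
- a step written with two of one species runs at k times the square of its concentration and takes two of it each time
- as a solid, counted per litre of solution: E
- at the start none of E is in solution
- run time (flask): 20 h

The first holds that the solution stays near empty, so that dissolving delivers 174% of the charge by 20 h: at that full pace of 0.191 M h⁻¹ the 2.2 M of E lasts 11.5 h, and G collects what the side steps spare.

The second, whose side I take, freezes what is nearly constant. Z, though not in excess, can stand roughly at its charge, as a pseudo-first-order partner of J, since even with J at the solubility the half-life of Z by that step is 32.6 h, longer than the run of 20 h, and the same step is a slow drain on J, whose half-life by it, 58 h, is longer than the 7.0 h of ring closure. Dissolved J can stand too: the concentration at which dissolving, its coefficient times the gap to saturation, equals ring closure plus the step with Z plus twice the dimer step is the holding level, 0.477 M, which is lower than the solubility of 0.78 M. I count the climb towards that level as a lag of 2.25 h, the inverse slope of the balance, and let G grow after it at a steady 0.0475 M h⁻¹, so by 20 h I reckon 38.3% of the charge. At that level the solid lasts 25.4 h, longer than the run.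

Under elm the level rises to 0.873 M, under larch to 0.583 M, but the solid then lasts 9.81 h and 18.1 h, shorter than the run, so my reckoning stops there and ranks neither.

The forecast, which holds that “dissolution balances ring closure and the dimer and Z side reactions”, gives 38.6% (36.5% to 40.5%), chooses elm, and gives 53.5% (50% to 57%) after it.

The flask gives 38.1% of G, and elm is the better change, gaining 14 percentage points against 10 points for larch and reaching 52.2%. At 10.0 h J in the flask stood at 21.4% of the charge, where the holding level is 21.7%. The near-empty view keeps the opening hours: by 2.00 h the flask had dissolved 14.0% of its E, against the 17.4% of that view. For the same flask stopped at 5.0 h, the level and lag give 5.94% of G, and that flask reads 6.26%.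

(The rate constants come from no measurement.)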